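The target is a single 35-membered ring (C1–C34 plus the ring oxygen) whose only functional group is the lactone at C1. The C21–C22 bond lies in bare polymethylene, with C2–C21 on the acyl side and C22–C34 on the alkoxy side. The key step exploits this strain-free, unfunctionalised stretch by making the bond as a traceless alkene. Tandem ring-closing metathesis and hydrogenation of the open-chain ester tetradec-13-enyl docos-21-enoate joins C21 to C22, expels ethene and saturates the ring in one operation. This cut also uncovers two identical undec-10-enyl arms, so the diene comes from a twofold copper-catalysed Grignard coupling on one simple dibromo ester.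

Key step: step 3

Remark on numbering: C1 is the lactone carbonyl carbon, and C2 to C34 follow the chain round to the ring oxygen. The target has no stereocentre.

Step 1
Reactants: 1 11-bromoundecanoic acid; 2 3-bromopropan-1-ol
Product: 3 3-bromopropyl 11-bromoundecanoate
Conditions: p-TsOH·H2O (5 mol %), toluene, Dean–Stark trap, reflux
Reagents that add atoms: none
Why: Fischer esterification driven by azeotropic removal of water; both primary C–Br bonds are inert to catalytic sulfonic acid, and in acidic medium no carboxylate is present that could displace bromide.

Step 2
Reactants: 3 3-bromopropyl 11-bromoundecanoate; 4 11-bromoundec-1-ene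
Product: 6 tetradec-13-en-1-yl docos-21-enoate, via undec-10-en-1-ylmagnesium bromide 5 (not isolated)
Conditions: 4 (2.6 equiv), Mg, THF, 40 °C; then added over 2 h to 3, Li2CuCl4 (6 mol %), NMP (8 equiv), THF, 0 to 20 °C; aq NH4Cl
Reagents that add atoms: magnesium, [Mg] (retained in 5 only, not in 6)
Why: Copper-catalysed alkyl–alkyl Kumada-type (Kochi–Tamura) coupling run at both ends in one flask; the magnesium cuprate formed from Li2CuCl4 should displace both primary bromides much faster than the slowly added Grignard reagent adds to the ester, a chemoselectivity for which the NMP co-solvent variant is known with bromo esters.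

Step 3
Reactants: 6 tetradec-13-en-1-yl docos-21-enoate
Product: 8 oxacyclopentatriacontan-2-one, via oxacyclopentatriacont-22-en-2-one 7 (not isolated)
Conditions: RuCl2(=CHPh)(PCy3)2 (first-generation Grubbs catalyst, 2 × 4 mol %), ClCH2CH2Cl (2 mM), 45 °C, Ar sparge, 6 added over 10 h; then concentrated to 0.05 M without work-up, H2 (50 bar), 80 °C
Reagents that add atoms: none
Why: Ring-closing olefin metathesis with in-situ hydrogenation (assisted tandem catalysis, a known pairing for saturated macrocyclic musks): the ruthenium benzylidene exchanges onto one vinyl terminus of 6, the tethered alkylidene undergoes [2+2] cycloaddition with the other vinyl group, and cycloreversion of the ruthenacyclobutane expels ethene and leaves C21=C22. The one ring formed, the 35-membered lactone ring, is closed end to end between the two chain termini; at this size there is neither angle strain nor transannular strain, so only entropy opposes closure. The selectivity needed is ring over chain (acyclic diene metathesis), and it is secured by 2 mM pseudo-dilution, by ethene removal and by the reversibility of the reaction, which lets oligomers backbite to the monomeric ring. In the substrate, the two equally unhindered terminal alkenes react fast, and the ester lies 19 and 12 CH2 groups away from them, too far to tie up ruthenium in a chelate. The bis(phosphine) catalyst at 45 °C should form little hydride before H2 is admitted, which guards against double-bond migration and thus against ring-contracted homologues. Under H2 the carbene is converted into RuHCl(H2)(PCy3)2, which saturates both geometric isomers of 7, so alkene geometry needs no control, no stereocentre arises and the ester is untouched.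

Compound list
1 | 11-bromoundecanoic acid | OC(=O)CCCCCCCCCCBr | starting material
2 | 3-bromopropan-1-ol | OCCCBr | starting material
3 | 3-bromopropyl 11-bromoundecanoate | O=C(CCCCCCCCCCBr)OCCCBr | intermediate
4 | 11-bromoundec-1-ene | C=CCCCCCCCCCBr | starting material
5 | undec-10-en-1-ylmagnesium bromide | C=CCCCCCCCCC[Mg]Br | intermediate
6 | tetradec-13-en-1-yl docos-21-enoate | C=CCCCCCCCCCCCCCCCCCCCC(=O)OCCCCCCCCCCCCC=C | intermediate
7 | oxacyclopentatriacont-22-en-2-one (E/Z mixture, C21=C22 in chain numbering) | O=C1CCCCCCCCCCCCCCCCCCCC=CCCCCCCCCCCCCO1 | intermediate
8 | oxacyclopentatriacontan-2-one (tetratriacontan-34-olide) | O=C1CCCCCCCCCCCCCCCCCCCCCCCCCCCCCCCCCO1 | target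

Total step count: 3. Longest linear sequence: 3 steps (1 to 3 to 6 to 8).

Steps most likely to fail

Risk 1 (step 3): Chain growth by intermolecular metathesis may outrun ring closure. A terminal double bond may migrate before closure, so that the ring loses a CH2 group. Saturation may also stall at the low ruthenium concentration. The fallback replaces metathesis by a reductive carbonyl coupling that closes the same C21–C22 bond. It sets out from 6, whose two vinyl groups are cleaved by ozonolysis (O3, CH2Cl2, −78 °C; Me2S) to 13-oxotridecyl 21-oxohenicosanoate F1. Slow addition of this dialdehyde to low-valent titanium (TiCl3(DME)1.5, Zn–Cu couple, DME, reflux) is a McMurry coupling, in which aldehydes react well before an ester does. It should close the ring irreversibly and comes back to the route at 7, now isolated, which is hydrogenated over Pd/C (H2, EtOAc) to 8.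

Risk 2 (step 2): Addition of the Grignard reagent to the ester carbonyl, an incomplete second substitution and homocoupling of the Grignard reagent may erode the double coupling. The fallback makes both C–C bonds before the ester exists and sets out from 1 and 5. Acid 1 is first turned into its magnesium carboxylate with MeMgCl (THF, −20 °C) and then coupled with 5 under Li2CuCl4 catalysis to docos-21-enoic acid F2. A second portion of 5 opens oxetane (C1COC1; CuI 10 mol %, THF) to tetradec-13-en-1-ol F3. Steglich esterification of the two (DCC, DMAP, CH2Cl2) comes back to the route at 6.

Risk 3 (step 1): The equilibrium may stop short of full conversion, and long heating with acid may bring about self-etherification of the bromo alcohol. The fallback uses irreversible acyl transfer and sets out from 1. Oxalyl chloride (cat. DMF, CH2Cl2) converts 1 into 11-bromoundecanoyl chloride F4, and treatment with 2 and pyridine at 0 °C comes back to the route at 3.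

Further compounds
F1 | step 3 | 13-oxotridecyl 21-oxohenicosanoate | O=CCCCCCCCCCCCCCCCCCCCC(=O)OCCCCCCCCCCCCC=O
F2 | step 2 | docos-21-enoic acid | C=CCCCCCCCCCCCCCCCCCCCC(=O)O
F3 | step 2 | tetradec-13-en-1-ol | C=CCCCCCCCCCCCCO
F4 | step 1 | 11-bromoundecanoyl chloride | O=C(Cl)CCCCCCCCCCBr
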